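**Strategy.** The C3 hydroxyl and the C6 chlorine of the cyclohexene ring are cis-1,4 across C4=C5 and both syn to the C1 carbon that carries CH2OBz. Both C–heteroatom bonds are therefore made in one palladium(II)-catalysed intramolecular cis-1,4-chlorolactonisation of a cyclohexa-3,5-diene: the C1 carboxyl group, the future CH2OBz carbon, adds to C3 and chloride adds to C6, which closes a 6-oxabicyclo[3.2.1]octenone, sets C3 and C6 relative to C1 and C2 and differentiates O3 from O2. The precursor is unprotected (1S,2R)-1,2-dihydroxycyclohexa-3,5-diene-1-carboxylic acid, made by microbial cis-dihydroxylation of benzoic acid, which supplies C1 and C2.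

Key step: step 2

Remarks. (i) Ring atoms keep the target numbering throughout: C1 = C(OH)(CH2O–), C2 = CH–OBz, C3 = CH–OH, C4=C5, C6 = CHCl; O2 and O3 are the oxygens on C2 and C3. (ii) Assumption: diol acid 2 is not treated as a catalogue chemical and is made in step 1 with the known blocked mutant strain; the cells regenerate NADH from the fructose feed.

**Step 1**
Reactants: 1 benzoic acid
Product: 2 (1S,2R)-1,2-dihydroxycyclohexa-3,5-diene-1-carboxylic acid
Conditions: Ralstonia eutropha B9 (whole cells), benzoate fed as sodium salt, fructose, mineral salts medium, air, 30 °C, pH 7; then pH 3, EtOAc extraction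
Reagents that add atoms: dioxygen, O=O
Why: Benzoate 1,2-dioxygenase of the mutant, which lacks the diol dehydrogenase, adds O2 suprafacially across C1–C2 in an enzymatic dearomatising cis-dihydroxylation, and the active site alone fixes C1 (S) and C2 (R).

**Step 2**
Reactants: 2 (1S,2R)-1,2-dihydroxycyclohexa-3,5-diene-1-carboxylic acid
Product: 4 (1S,2R,5S,8R)-2-chloro-1,8-dihydroxy-6-oxabicyclo[3.2.1]oct-3-en-7-one, via allylpalladium lactone 3 (not isolated)
Conditions: Pd(OAc)2 (5 mol %), LiCl (3 equiv), p-benzoquinone (1.5 equiv), acetone/AcOH 4:1, 20 °C, dark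
Reagents that add atoms: lithium chloride, [Li+].[Cl-]
Why: Proposed new method: palladium(II) binds the diene on the face of the two free hydroxyls (the C2–OH can ligate the metal), the pseudoaxial C1 carboxylate attacks the diene terminus C3 anti to palladium to give the (η3-allyl)palladium lactone 3, and in the chloride-rich medium external chloride attacks the benzoquinone-activated allyl terminus C6, again anti to palladium, after which benzoquinone reoxidises Pd(0). The closest known reaction type is the palladium(II)/benzoquinone 1,4-chlorolactonisation of cyclohexadienylacetic acids, which gives fused lactones by the same anti/anti sequence; what is new is a carboxyl group bound directly to the ring, which has to close a bridged lactone of the kind known from halolactonisation of cyclohex-3-enecarboxylic acids. The γ-lactone ring closes 5-exo on C3 (C5 would be 5-endo, C6 would give a β-lactone) and completes the 6-oxabicyclo[3.2.1]oct-3-en-7-one. C3 is controlled by the tether, because the carboxylate oxygen can reach only the ring face that carries the carboxyl group, and C6 is controlled by the mechanism, because two successive anti attacks place chlorine cis to the lactone oxygen. The step needs 1,4- rather than 1,2-delivery of chloride, secured by the new C3–O bond, which is locked antiperiplanar to palladium and deactivates the neighbouring terminus C4, and it needs outer-sphere attack in both events, secured by excess LiCl, which keeps carboxylate off the metal. The diol stays unprotected because a group on O2 would cover the face that palladium must occupy.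

**Step 3**
Reactants: 4 (1S,2R,5S,8R)-2-chloro-1,8-dihydroxy-6-oxabicyclo[3.2.1]oct-3-en-7-one
Product: 5 (1S,2R,5S,8R)-2-chloro-1-hydroxy-7-oxo-6-oxabicyclo[3.2.1]oct-3-en-8-yl benzoate
Conditions: BzCl (1.2 equiv), pyridine, CH2Cl2, 0 °C
Reagents that add atoms: benzoyl chloride, O=C(Cl)c1ccccc1
Why: Pyridine-mediated O-acylation (Einhorn variant of the Schotten–Baumann reaction) should take the secondary O2 hydroxyl only, because O3 is tied up in the lactone and the tertiary bridgehead α-hydroxy lactone oxygen is too hindered to react at 0 °C; no stereocentre is touched.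

**Step 4**
Reactants: 5 (1S,2R,5S,8R)-2-chloro-1-hydroxy-7-oxo-6-oxabicyclo[3.2.1]oct-3-en-8-yl benzoate
Product: 7 (1R,2S,5R,6R)-5-chloro-2,6-dihydroxy-6-(hydroxymethyl)cyclohex-3-en-1-yl benzoate, via bridged lactol 6 (not isolated)
Conditions: LiBH4 (2 equiv), THF, −20 to 0 °C; AcOH/H2O quench at 0 °C
Reagents that add atoms: none
Why: In this borohydride reduction of a lactone to a diol the C1 alkoxyborohydride should deliver hydride to the adjacent strained lactone carbonyl much faster than to the conjugated secondary benzoate, lactol 6 opens and is reduced again, and the cold aprotic medium should suppress benzoyl migration and oxirane closure onto C6; no stereocentre is formed or touched.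

**Step 5**
Reactants: 7 (1R,2S,5R,6R)-5-chloro-2,6-dihydroxy-6-(hydroxymethyl)cyclohex-3-en-1-yl benzoate
Product: 8 [(1R,2R,5S,6R)-6-(benzoyloxy)-2-chloro-1,5-dihydroxycyclohex-3-en-1-yl]methyl benzoate
Conditions: BzCl (1.05 equiv), 2,4,6-collidine, CH2Cl2, −40 to −10 °C
Reagents that add atoms: benzoyl chloride, O=C(Cl)c1ccccc1
Why: Kinetic O-acylation with an acid chloride and a hindered pyridine base at low temperature should select the primary hydroxyl over the secondary allylic C3–OH and the tertiary C1–OH, and the weak base leaves the chlorohydrin and the O2 benzoate in place.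

**Compound list**
1 | benzoic acid | OC(=O)c1ccccc1 | starting material
2 | (1S,2R)-1,2-dihydroxycyclohexa-3,5-diene-1-carboxylic acid (hydroxyls cis) | OC(=O)[C@@]1(O)[C@H](O)C=CC=C1 | intermediate
3 | (η3-allyl)palladium(II) chloride complex of the bridged hydroxy lactone, Pd on C4–C6 on the face anti to the lactone bridge (SMILES drawn as the η1-C4 form) | O=C1O[C@H]2[C@H]([Pd]Cl)C=C[C@]1(O)[C@@H]2O | intermediate (not isolated)
4 | (1S,2R,5S,8R)-2-chloro-1,8-dihydroxy-6-oxabicyclo[3.2.1]oct-3-en-7-one | O=C1O[C@H]2C=C[C@@H](Cl)[C@]1(O)[C@@H]2O | intermediate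
5 | (1S,2R,5S,8R)-2-chloro-1-hydroxy-7-oxo-6-oxabicyclo[3.2.1]oct-3-en-8-yl benzoate | O=C1O[C@H]2C=C[C@@H](Cl)[C@]1(O)[C@@H]2OC(=O)c1ccccc1 | intermediate
6 | (1S,2R,5S,8R)-2-chloro-1,7-dihydroxy-6-oxabicyclo[3.2.1]oct-3-en-8-yl benzoate (lactol, both C7 epimers) | OC1O[C@H]2C=C[C@@H](Cl)[C@]1(O)[C@@H]2OC(=O)c1ccccc1 | intermediate (not isolated)
7 | (1R,2S,5R,6R)-5-chloro-2,6-dihydroxy-6-(hydroxymethyl)cyclohex-3-en-1-yl benzoate | OC[C@]1(O)[C@H](Cl)C=C[C@H](O)[C@H]1OC(=O)c1ccccc1 | intermediate
8 | [(1R,2R,5S,6R)-6-(benzoyloxy)-2-chloro-1,5-dihydroxycyclohex-3-en-1-yl]methyl benzoate | O=C(OC[C@]1(O)[C@H](Cl)C=C[C@H](O)[C@H]1OC(=O)c1ccccc1)c1ccccc1 | target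

**Total step count:** 5
**Longest linear sequence:** 5 steps

**Steps most likely to fail**

1. Step 2 (the labelled step). Process at risk: the bridged 5-exo closure may be slower than intermolecular acetate capture of the palladium–diene complex, than Diels–Alder consumption of the diene by benzoquinone or than acid-induced rearomatisation, and chloride may be delivered to C4 instead of C6. Fallback with known chemistry, the intermolecular version of the same 1,4-oxidation, sets out from 2 and comes back at 8. Acid 2 is esterified with TMSCHN2 (MeOH/toluene, 0 °C) to methyl (1S,2R)-1,2-dihydroxycyclohexa-3,5-diene-1-carboxylate F1, which is reduced with LiAlH4 (THF, 0 °C) to (1R,2R)-1-(hydroxymethyl)cyclohexa-3,5-diene-1,2-diol F2. BzCl (2.1 equiv, pyridine, 0 °C) should acylate the primary and the secondary hydroxyl to give [(1R,6R)-6-(benzoyloxy)-1-hydroxycyclohexa-2,4-dien-1-yl]methyl benzoate F3. Palladium(II)/benzoquinone 1,4-chloroacetoxylation (Pd(OAc)2, LiCl, LiOAc, p-benzoquinone, AcOH, 20 °C) should then place acetate on C3 anti to the neighbouring O2 benzoate, with the free tertiary hydroxyl holding palladium on its own face, and chloride on C6 cis to the acetate. This would give [(1R,2R,5S,6R)-5-acetoxy-6-(benzoyloxy)-2-chloro-1-hydroxycyclohex-3-en-1-yl]methyl benzoate F4. Acid-catalysed methanolysis (AcCl cat., MeOH, 0 °C), which cleaves acetates faster than benzoates, should give 8.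

2. Step 4. Process at risk: hydride attack on the O2 benzoate, benzoyl shift from O2 to the O3 alkoxide freed on ring opening, or oxirane closure of the C1 alkoxide onto C6. The fallback sets out from 5 and comes back at 7. The reduction is split into two redox stages with a non-basic second stage. LiAlH(OtBu)3 (THF, −40 °C), a reagent established for partial reduction of O-benzoylated lactones, should stop at lactol 6, which is isolated this time. The lactol is then reduced through its hydroxy-aldehyde form in acidic medium with Me4NBH(OAc)3 (MeCN/AcOH, 0 °C) to 7. No new compound arises (F0).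

3. Step 5. Process at risk: loss of site selectivity, because the primary hydroxyl is neopentyl-like, so that acylation of O3 and double benzoylation compete. The fallback sets out from 7 and comes back at 8. Kinetic discrimination is replaced by diol recognition: Me2SnCl2 (5 mol %), BzCl (1.1 equiv), iPr2NEt, THF, 20 °C. The tin catalyst chelates the CH2OH/C1–OH 1,2-diol and activates its primary oxygen, whereas the isolated C3 hydroxyl is not activated. No new compound arises (F0).

**Further compounds**
F1 | step 2 | methyl (1S,2R)-1,2-dihydroxycyclohexa-3,5-diene-1-carboxylate | COC(=O)[C@@]1(O)[C@H](O)C=CC=C1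
F2 | step 2 | (1R,2R)-1-(hydroxymethyl)cyclohexa-3,5-diene-1,2-diol | OC[C@@]1(O)[C@H](O)C=CC=C1
F3 | step 2 | [(1R,6R)-6-(benzoyloxy)-1-hydroxycyclohexa-2,4-dien-1-yl]methyl benzoate | O=C(OC[C@@]1(O)[C@H](OC(=O)c2ccccc2)C=CC=C1)c1ccccc1
F4 | step 2 | [(1R,2R,5S,6R)-5-acetoxy-6-(benzoyloxy)-2-chloro-1-hydroxycyclohex-3-en-1-yl]methyl benzoate | O=C(OC[C@]1(O)[C@H](Cl)C=C[C@H](OC(C)=O)[C@H]1OC(=O)c1ccccc1)c1ccccc1
F0 | step 4 | none | none
F0 | step 5 | none | none
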